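The runs come from a simulation for an exercise; scatter was added.

I started from a ratio: the extra product per extra coupling partner between the two earlier runs, the summer run and the dusk run, dusk being the very flask asked about.

| flask | starting material | coupling partner | initiator | remark | time |
|---|---|---|---|---|---|
| dusk | 0.050 M | 1 equiv | 0.5 mol% | the very flask that is asked about, followed so far |  |
| summer | 0.050 M | 0.67 equiv | 0.5 mol% | run made earlier |  |
| flask | 0.050 M | 1.00 equiv | 0.5 mol% |  | 6.0 h |

| run | time / h | product / % | starting material / % |
|---|---|---|---|
| dusk | 0.333 | 12 | 88 |
| dusk | 0.833 | 26 | 74 |
| dusk | 1.50 | 37 | 66 |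
| dusk | 2.50 | 36 | 67 |
| dusk | 4.00 | 34 | 67 |
| summer | 1.33 | 30 | 70 |
| summer | 2.50 | 28 | 72 |
| summer | 4.00 | 28 | 71 |
| summer | 5.00 | 32 | 70 |
| summer | 6.00 | 30 | 68 |

(readings scatter by 1.5 percentage points)

- larch: at 6.0 h take out 90 % of the product then present, then wait 6.0 h
- cedar: change nothing and wait 6.0 h more
- maple: at 6.0 h add coupling partner, 50.0 % of the amount charged, then wait 6.0 h
- ash: at 6.0 h add starting material, 50.0 % of the amount charged, then wait 6.0 h

- product taken out counts as made
- the analysis behind the earlier runs scatters by 1.5 percentage points, standard deviation
- additions bring no volume worth counting

- product, in percent of the starting material first charged, at 6.0 h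
- which option adds most product ("none" when 2 percentage points or less is all one gets) (larch / cedar / maple / ash / none)
- product present, with what was taken out counted in, in percent of the starting material first charged, after maple
- product present, with what was taken out counted in, in percent of the starting material first charged, after ash

Product read flat from 1.50 h on in dusk and from the first reading on in summer, averaging 35.7 % in dusk and 29.6 % in summer, so the extra partner of dusk returned a marginal yield of 18.4 %. I read this as a race for the coupling partner, which I assumed was spent two ways: a coupling drawing at a steady rate r, read from the first dusk point as 0.360 h⁻¹, whatever [coupling partner] is, and a first-order loss k[coupling partner] to something unseen. The plateau is then c·ln(1+b/c), with b the partner charged as a share of the starting material, and the marginal yield is c/(c+b). That reading, with the scatter of the plateaus in it, put at 18.8 % of the starting material charged the crossing amount c = r/k, the [coupling partner] at which loss and coupling go equally fast. Above it the loss leads. The rule returned 34.7 % for dusk and 28.5 % for summer.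

Then I ranked the times. The loss came first, with time c/r of 0.522 h. Next came the stop of the coupling, near 0.990 h. Slower was 2.77 h, the time the draw needs for the starting material, so the stop came first and starting material stayed behind. After these came the look at 6.0 h, where I said 35.7 %. The flat plateau promised nothing from cedar or larch, and ash brings no partner. Maple does: taking the draw as proportional to [starting material], the crossing falls to 12.1 %, and the rule gives 20 percentage points more, so 55.7 %.

The forecast, on the grounds “Mass balance holds, so this looks like a plateau, not side loss”, said 35.5 %, larch as best, 43.3 % and 43.3 %; the flask gave 35.5 %, maple, 56.1 % and 35.5 %.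

    coupling partner → decomposed reagent (k = 4.20 × 10⁻⁴ s⁻¹)
    initiator → 2 initiating radical (k = 2.50 × 10⁻⁷ s⁻¹)
    coupling partner + first chain carrier → product + second chain carrier (k = 1.50 × 10⁵ M⁻¹ s⁻¹)
    starting material + second chain carrier → by-product + first chain carrier (k = 3.90 × 10⁵ M⁻¹ s⁻¹)
    2 second chain carrier → ended chains (k = 1.00 × 10⁹ M⁻¹ s⁻¹)
    starting material + initiating radical → capped initiator + first chain carrier (k = 2.80 × 10⁶ M⁻¹ s⁻¹)

At 0.275 h the flask's coupling partner had a half-life of 0.46 h by the step to decomposed reagent against 1.3 h by coupling. By 3.00 h the flask held 0.0323 M of decomposed reagent beside 35.5 % of product, with the coupling partner, its limiting reagent, at 0 %, and maple's reckoned 20 points stood against 21 points. On the neighbour charged with 4.00 equiv, the crossing amount gives 58.4 %, and that flask holds 55.0 % of product at 6.00 h.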